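The flavonol is cut through ring C. C2, C3 and C4 form a three-carbon bridge between C4a of ring A and C1′ of ring B, with heteroatoms at C2 (O1) and C4 (C=O); this is the 1,3-pattern of a 3,5-diarylisoxazole. One nitrile oxide–alkyne cycloaddition forms the C2–C3 bond and the C4–O bond and delivers the masked 1,3-dicarbonyl unit. The alkyne partner is a terminal arylacetylene carrying ring A with the 8-benzyl group in place, the future O1 as a benzyl ether and the other phenols as methyl ethers; the dipole comes from 3,4-dimethoxybenzaldoxime. Hydrogenolysis, acid-induced ring closure, C3 hydroxylation and demethylation finish the synthesis.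

Key step: step 8

Remark: the target is achiral; carbinol 3 is the only chiral compound of the route, forms as a racemate and loses its stereocentre in step 2. 4-Methoxyphenylmagnesium bromide is taken as the commercial THF solution.

**Route**

Step 1
Reactants: 1 2-hydroxy-4,6-dimethoxybenzaldehyde; 2 4-methoxyphenylmagnesium bromide
Product: 3 rac-2-[hydroxy(4-methoxyphenyl)methyl]-3,5-dimethoxyphenol
Conditions: 2 (2.5 equiv), THF, 0 °C to rt; sat. aq NH4Cl; used crude
Reagents that add atoms: none
Why: Grignard 1,2-addition to the aldehyde, in which the first equivalent of 2 is spent as base on the phenol, the magnesium phenoxide chelates and activates the formyl group for the second equivalent, and the new carbinol stereocentre forms as a racemate that step 2 removes.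

Step 2
Reactants: 3 rac-2-[hydroxy(4-methoxyphenyl)methyl]-3,5-dimethoxyphenol
Product: 4 3,5-dimethoxy-2-(4-methoxybenzyl)phenol
Conditions: Et3SiH (3 equiv), CF3CO2H (5 equiv), CH2Cl2, 0 °C, 3 added slowly
Reagents that add atoms: none
Why: Ionic hydrogenation, in which the acid ionises the doubly benzylic alcohol to a cation stabilised by both oxygenated rings (a protonated ortho-quinone methide) and the silane, kept in excess over the slowly added carbinol, should reduce it by hydride transfer before it can alkylate another arene, while the phenol and the aryl methyl ethers are inert.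

Step 3
Reactants: 4 3,5-dimethoxy-2-(4-methoxybenzyl)phenol
Product: 6 2-hydroxy-4,6-dimethoxy-3-(4-methoxybenzyl)benzaldehyde, via hydroxymethylphenol 5 (not isolated)
Conditions: MgCl2 (2 equiv), Et3N (4 equiv), (CH2O)n (6 equiv), MeCN, reflux; 1 M HCl
Reagents that add atoms: paraformaldehyde (as formaldehyde), C=O
Why: Magnesium-mediated ortho-formylation (Casnati–Skattebøl type), in which the magnesium phenoxide delivers formaldehyde within a chelate to the only free ortho carbon and not to the para position between the methoxy groups, and hydroxymethylphenol 5 is oxidised in place by a second formaldehyde through Oppenauer-type hydride transfer.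

Step 4
Reactants: 6 2-hydroxy-4,6-dimethoxy-3-(4-methoxybenzyl)benzaldehyde
Product: 7 2-(benzyloxy)-4,6-dimethoxy-3-(4-methoxybenzyl)benzaldehyde
Conditions: BnBr (1.3 equiv), K2CO3 (2 equiv), DMF, 60 °C
Reagents that add atoms: benzyl bromide, BrCc1ccccc1
Why: Williamson etherification of the only acidic site in a polar aprotic solvent, which marks the future O1 with the one protecting group that hydrogenolysis will later remove.

Step 5
Reactants: 7 2-(benzyloxy)-4,6-dimethoxy-3-(4-methoxybenzyl)benzaldehyde
Product: 8 2-(benzyloxy)-1-ethynyl-4,6-dimethoxy-3-(4-methoxybenzyl)benzene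
Conditions: dimethyl (1-diazo-2-oxopropyl)phosphonate (2 equiv), K2CO3 (3 equiv), MeOH–THF, 0 °C to rt
Reagents that add atoms: dimethyl (1-diazo-2-oxopropyl)phosphonate, COP(=O)(OC)C(=[N+]=[N-])C(C)=O
Why: Ohira–Bestmann (Seyferth–Gilbert) homologation, in which methanolysis of the reagent releases the diazomethylphosphonate anion that olefinates the non-enolisable aldehyde to a diazoalkene, which loses N2 and rearranges by 1,2-hydride shift to the terminal alkyne under mild base that leaves the benzyl and methyl ethers untouched.

Step 6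
Reactants: 9 3,4-dimethoxybenzaldehyde
Product: 10 (E)-3,4-dimethoxybenzaldehyde oxime
Conditions: NH2OH·HCl (1.2 equiv), NaOAc (1.5 equiv), EtOH–H2O, rt
Reagents that add atoms: hydroxylamine hydrochloride, NO.Cl
Why: Oxime condensation of an aromatic aldehyde under acetate buffering, which should give the thermodynamically preferred E-aldoxime.

Step 7
Reactants: 10 (E)-3,4-dimethoxybenzaldehyde oxime
Product: 11 (Z)-N-hydroxy-3,4-dimethoxybenzimidoyl chloride
Conditions: N-chlorosuccinimide (1.05 equiv), DMF, rt; aqueous work-up, used directly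
Reagents that add atoms: N-chlorosuccinimide, O=C1CCC(=O)N1Cl
Why: Chlorination of the aldoxime C–H with N-chlorosuccinimide is the standard route to hydroximoyl chlorides, and isolating 11 after one equivalent of oxidant ensures that no electrophilic chlorine ever meets the electron-rich ring A of the alkyne.

Step 8
Reactants: 8 2-(benzyloxy)-1-ethynyl-4,6-dimethoxy-3-(4-methoxybenzyl)benzene; 11 (Z)-N-hydroxy-3,4-dimethoxybenzimidoyl chloride
Product: 13 5-[2-(benzyloxy)-4,6-dimethoxy-3-(4-methoxybenzyl)phenyl]-3-(3,4-dimethoxyphenyl)isoxazole, via 3,4-dimethoxybenzonitrile oxide 12 (not isolated)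
Conditions: 11 (2 equiv), Et3N (2.2 equiv, added over 8 h), CH2Cl2, rt
Reagents that add atoms: none
Why: Et3N dehydrochlorinates 11 to nitrile oxide 12, whose C≡N–O dipole adds across the terminal triple bond of 8 in a concerted but asynchronous suprafacial (3+2) cycloaddition, the Huisgen nitrile oxide–alkyne reaction that is the standard entry to isoxazoles. The one new ring, the isoxazole, closes intermolecularly as the dipole carbon bonds to the terminal alkyne carbon (future C2–C3) and the dipole oxygen to the aryl-bearing alkyne carbon (future C4–O) in the same transition state, and the adduct is aromatic as formed. No stereocentre is created. The step needs regioselectivity for the 3,5-diaryl isomer, which the monosubstituted alkyne secures: the larger HOMO coefficient of the electron-rich arylacetylene and the open space both lie at the CH terminus, where the bulky aryl-bearing dipole carbon bonds, while the benzyloxy and methoxy groups flanking the internal carbon admit only the small oxygen terminus. It also needs the cycloaddition to outrun dimerisation of 12 to the furoxan, which slow release of the dipole by metered base in the presence of the alkyne and an excess of 11 should ensure. Ring A bears no free phenol and meets no electrophilic halogen, so the electron-rich arene and the ethers stay intact.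

Step 9
Reactants: 13 5-[2-(benzyloxy)-4,6-dimethoxy-3-(4-methoxybenzyl)phenyl]-3-(3,4-dimethoxyphenyl)isoxazole
Product: 15 2-(3,4-dimethoxyphenyl)-5,7-dimethoxy-8-(4-methoxybenzyl)-4H-chromen-4-one, via enaminone 14 (not isolated)
Conditions: H2 (3 bar), 10% Pd/C, EtOH–EtOAc, rt; filter; conc. HCl (2 equiv), EtOH, reflux
Reagents that add atoms: none
Why: Catalytic hydrogenolysis cleaves the weak N–O bond of the isoxazole and the benzylic C–O bond in one operation (the known reductive opening of isoxazoles to β-enaminones), and on acidification the freed phenol adds to the enamine carbon (future C2) and ammonia is expelled in a conjugate addition–elimination cyclocondensation that can only give the 8-benzylflavone because the other ortho oxygen is still a methyl ether.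

Step 10
Reactants: 15 2-(3,4-dimethoxyphenyl)-5,7-dimethoxy-8-(4-methoxybenzyl)-4H-chromen-4-one
Product: 18 2-(3,4-dimethoxyphenyl)-3-hydroxy-5,7-dimethoxy-8-(4-methoxybenzyl)-4H-chromen-4-one, via 3-lithioflavone 16 (not isolated), via lithium trimethoxyborate 17 (not isolated)
Conditions: LiN(iPr)2 (1.5 equiv), THF, −78 °C; B(OMe)3 (3 equiv), −78 to 0 °C; AcOH, 30% H2O2, 0 °C to rt
Reagents that add atoms: lithium diisopropylamide, [Li+].CC(C)[N-]C(C)C; trimethyl borate, COB(OC)OC; hydrogen peroxide, OO
Why: C3 lithiation of a flavone followed by borylation and peroxide oxidation is a known flavone-to-flavonol conversion, in which the amide base at −78 °C removes the vinylic C3–H next to the chelating C4 carbonyl much faster than the diarylmethane CH2 to give 16, the borate traps the anion as 17, and peroxide turns the C–B bond into the C3–OH of 18 by 1,2-migration of carbon from boron to oxygen.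

Step 11
Reactants: 18 2-(3,4-dimethoxyphenyl)-3-hydroxy-5,7-dimethoxy-8-(4-methoxybenzyl)-4H-chromen-4-one
Product: 19 8-p-hydroxybenzylquercetin, 2-(3,4-dihydroxyphenyl)-3,5,7-trihydroxy-8-(4-hydroxybenzyl)-4H-chromen-4-one
Conditions: BBr3 (12 equiv), CH2Cl2, −78 °C to rt; MeOH then H2O
Reagents that add atoms: none
Why: Lewis-acid ether cleavage, in which BBr3 complexes each methoxy oxygen and bromide removes the methyl group by SN2 as is established for polymethoxyflavonols, and the cold start with only a room-temperature finish avoids the hot protic acid that could open ring C or shift the C8 benzyl group (Wessely–Moser-type isomerisation) before aqueous methanol hydrolyses the boron–oxygen bonds.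

**Compound list**

1 | 2-hydroxy-4,6-dimethoxybenzaldehyde | COc1cc(O)c(C=O)c(OC)c1 | starting material
2 | 4-methoxyphenylmagnesium bromide (THF solution) | COc1ccc([Mg]Br)cc1 | starting material
3 | rac-2-[hydroxy(4-methoxyphenyl)methyl]-3,5-dimethoxyphenol (racemate) | COc1ccc(C(O)c2c(O)cc(OC)cc2OC)cc1 | intermediate
4 | 3,5-dimethoxy-2-(4-methoxybenzyl)phenol | COc1ccc(Cc2c(O)cc(OC)cc2OC)cc1 | intermediate
5 | 2-(hydroxymethyl)-3,5-dimethoxy-6-(4-methoxybenzyl)phenol (hydroxymethylphenol, not isolated) | COc1ccc(Cc2c(O)c(CO)c(OC)cc2OC)cc1 | intermediate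
6 | 2-hydroxy-4,6-dimethoxy-3-(4-methoxybenzyl)benzaldehyde | COc1ccc(Cc2c(O)c(C=O)c(OC)cc2OC)cc1 | intermediate
7 | 2-(benzyloxy)-4,6-dimethoxy-3-(4-methoxybenzyl)benzaldehyde | COc1ccc(Cc2c(OC)cc(OC)c(C=O)c2OCc2ccccc2)cc1 | intermediate
8 | 2-(benzyloxy)-1-ethynyl-4,6-dimethoxy-3-(4-methoxybenzyl)benzene | COc1ccc(Cc2c(OC)cc(OC)c(C#C)c2OCc2ccccc2)cc1 | intermediate
9 | 3,4-dimethoxybenzaldehyde | COc1ccc(C=O)cc1OC | starting material
10 | (E)-3,4-dimethoxybenzaldehyde oxime | COc1ccc(/C=N/O)cc1OC | intermediate
11 | (Z)-N-hydroxy-3,4-dimethoxybenzimidoyl chloride | COc1ccc(/C(Cl)=N/O)cc1OC | intermediate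
12 | 3,4-dimethoxybenzonitrile oxide (not isolated) | COc1ccc(C#[N+][O-])cc1OC | intermediate
13 | 5-[2-(benzyloxy)-4,6-dimethoxy-3-(4-methoxybenzyl)phenyl]-3-(3,4-dimethoxyphenyl)isoxazole | COc1ccc(Cc2c(OC)cc(OC)c(-c3cc(-c4ccc(OC)c(OC)c4)no3)c2OCc2ccccc2)cc1 | intermediate
14 | (Z)-3-amino-3-(3,4-dimethoxyphenyl)-1-[2-hydroxy-4,6-dimethoxy-3-(4-methoxybenzyl)phenyl]prop-2-en-1-one (enaminone, not isolated) | COc1ccc(Cc2c(OC)cc(OC)c(C(=O)/C=C(\N)c3ccc(OC)c(OC)c3)c2O)cc1 | intermediate
15 | 2-(3,4-dimethoxyphenyl)-5,7-dimethoxy-8-(4-methoxybenzyl)-4H-chromen-4-one | COc1ccc(Cc2c(OC)cc(OC)c3c(=O)cc(-c4ccc(OC)c(OC)c4)oc23)cc1 | intermediate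
16 | 3-lithio-2-(3,4-dimethoxyphenyl)-5,7-dimethoxy-8-(4-methoxybenzyl)-4H-chromen-4-one (3-lithioflavone, not isolated) | COc1ccc(Cc2c(OC)cc(OC)c3c(=O)c([Li])c(-c4ccc(OC)c(OC)c4)oc23)cc1 | intermediate
17 | lithium [2-(3,4-dimethoxyphenyl)-5,7-dimethoxy-8-(4-methoxybenzyl)-4-oxo-4H-chromen-3-yl]trimethoxyborate (not isolated) | [Li+].COc1ccc(Cc2c(OC)cc(OC)c3c(=O)c([B-](OC)(OC)OC)c(-c4ccc(OC)c(OC)c4)oc23)cc1 | intermediate
18 | 2-(3,4-dimethoxyphenyl)-3-hydroxy-5,7-dimethoxy-8-(4-methoxybenzyl)-4H-chromen-4-one | COc1ccc(Cc2c(OC)cc(OC)c3c(=O)c(O)c(-c4ccc(OC)c(OC)c4)oc23)cc1 | intermediate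
19 | 8-p-hydroxybenzylquercetin | O=c1c(O)c(-c2ccc(O)c(O)c2)oc2c(Cc3ccc(O)cc3)c(O)cc(O)c12 | target

**Step count and risk**

Total steps: 11. Longest linear sequence: 9 steps (steps 1–5 and 8–11, from 1 to 19); steps 6 and 7 are a two-step side branch that joins at step 8.

Steps most likely to fail, riskiest first:

Step 8. Dimerisation of nitrile oxide 12 to its furoxan may outrun addition to the hindered, electron-rich alkyne, or part of the dipole may add with reversed orientation. The fallback sets out from alkyne 8 and comes back at isoxazole 13, building the heterocycle by condensation and cycloisomerisation instead of cycloaddition. Acyl Sonogashira coupling of 8 with 3,4-dimethoxybenzoyl chloride (PdCl2(PPh3)2, CuI, Et3N, THF, rt) should give 3-[2-(benzyloxy)-4,6-dimethoxy-3-(4-methoxybenzyl)phenyl]-1-(3,4-dimethoxyphenyl)prop-2-yn-1-one F1. Oximation (NH2OH·HCl, pyridine, EtOH) should give the ynone oxime F2. AuCl3-catalysed 5-endo-dig attack of the oxime oxygen on the alkyne carbon that bears ring A (CH2Cl2, rt) should then close 13. The nitrogen is fixed on the carbon attached to ring B by the connectivity of the ynone.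

Step 10. The base may deprotonate the diarylmethane CH2 in competition with C3, or the lithiated pyranone may ring-open before it is trapped. The fallback sets out from flavone 15 and comes back at flavonol 18 without any carbanion. Dimethyldioxirane (acetone–CH2Cl2, 0 °C to rt) should epoxidise the C2=C3 bond to the racemic cis-fused 2,3-epoxyflavanone F3. Catalytic TsOH in CH2Cl2 should open the epoxide at C2, where the cation is stabilised by O1 and ring B, and loss of the C3 proton gives 18.

Step 5. Olefination of the deactivated, doubly ortho-substituted aldehyde may be so slow that the diazophosphonate anion decomposes in methanol first. The fallback sets out from aldehyde 7 and comes back at alkyne 8 by the Corey–Fuchs sequence. CBr4 and PPh3 (CH2Cl2, 0 °C) should give 2-(benzyloxy)-1-(2,2-dibromovinyl)-4,6-dimethoxy-3-(4-methoxybenzyl)benzene F4. n-BuLi (2.2 equiv, THF, −78 °C, then H2O) should convert it into 8 by bromine–lithium exchange and Fritsch–Buttenberg–Wiechell rearrangement.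

**Further compounds**

F1 | step 8 | 3-[2-(benzyloxy)-4,6-dimethoxy-3-(4-methoxybenzyl)phenyl]-1-(3,4-dimethoxyphenyl)prop-2-yn-1-one | COc1ccc(Cc2c(OC)cc(OC)c(C#CC(=O)c3ccc(OC)c(OC)c3)c2OCc2ccccc2)cc1
F2 | step 8 | (Z)-oxime of F1 (hydroxyl syn to the alkynyl group) | COc1ccc(Cc2c(OC)cc(OC)c(C#C/C(=N\O)c3ccc(OC)c(OC)c3)c2OCc2ccccc2)cc1
F3 | step 10 | rac-2,3-epoxy-2-(3,4-dimethoxyphenyl)-5,7-dimethoxy-8-(4-methoxybenzyl)chroman-4-one (cis-fused, racemate, one enantiomer drawn) | COc1ccc(Cc2c(OC)cc(OC)c3c2O[C@@]2(c4ccc(OC)c(OC)c4)O[C@H]2C3=O)cc1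
F4 | step 5 | 2-(benzyloxy)-1-(2,2-dibromovinyl)-4,6-dimethoxy-3-(4-methoxybenzyl)benzene | COc1ccc(Cc2c(OC)cc(OC)c(C=C(Br)Br)c2OCc2ccccc2)cc1
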